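A direct plan would set C15 by allylboration of dodecanal A1 with a stoichiometric chiral borane to give (S)-pentadec-1-en-4-ol A2, then silylate, hydroformylate and allylborate again to reach the C11 carbinol A3; carbons are numbered from the lactone carbonyl C1 to the chain end C26.
A silicon tether on O11 and a rhodium-catalysed silylformylation–allylsilylation with Tamao oxidation would then give the syn,syn-triol A4.
Persilylation, ozonolysis, a third allylboration at C5, acryloylation and ring-closing metathesis would build the silylated lactone A5; a fourfold desilylation would end the route.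
Weak: the three allylborations would buy C15, C11 and C5 one at a time, each with a full equivalent of chiral reagent, and the last would act on a β-silyloxy aldehyde whose own bias need not agree with the reagent.
Weak: the tandem silylformylation would need a purpose-made diallylsilyl ether and high-pressure carbonylation, and would still relay only C9 and C7 from C11.
Weak: the run from the triol to the lactone would spend five steps and four silyl ethers on one new centre and one simple ring, and would leave a fourfold deprotection beside a base-sensitive hydroxy lactone.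

**Retrosynthetic overview**
- The only ring (O5–C1(=O)–C2=C3–C4–C5) is opened at the acyl bond C1–O5 and the Z-alkene C2=C3 is cut back to a C3 aldehyde, so the ring closes last, by lactonisation as the silyl groups fall.
- The all-syn array O5/O7/O9/O11, with one CH2 between neighbouring carbinols (C4–C11), is read as three acetaldehyde units: C4–C5, C6–C7 and C8–C9 are cut in one operation, a triple Mukaiyama aldol cascade of a vinyl tris(trimethylsilyl)silyl ether on the C9 aldehyde 14.
- In that flask C9, C7 and C5 are relayed 1,3-syn from C11, and every new oxygen arrives already protected by the silyl group of the enol ether; the precursor holds two stereocentres, the product five.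
- C15 is bought with (S)-epichlorohydrin and C11 is set once by catalysis on an unprotected diol; unlike the way from A1 through A2, A3, A4 and A5, no stoichiometric chiral reagent, tether, metathesis or separate polyol protection is needed.

Key step: step 7

Remark: C1–C26 are the carbons of the target (C1 lactone carbonyl, C5 ring carbinol, C26 chain end); "sisyl" means tris(trimethylsilyl)silyl, (Me3Si)3Si.
Assumption: with unbranched aliphatic alcohols the (S)-BINAP-modified iridium catalyst is taken to give the (R)-homoallylic alcohol; if the sense were the opposite, (R)-BINAP would be used in step 3.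

Step 1
Reactants: 1 (S)-epichlorohydrin; 2 decylmagnesium bromide
Product: 4 (S)-1,2-epoxytridecane, via chlorohydrin 3 (not isolated)
Conditions: 2 (1.1 equiv), CuI (5 mol %), THF, −40 → 0 °C; then aq. NaOH, rt
Reagents that add atoms: decylmagnesium bromide (2), CCCCCCCCCC[Mg]Br
Why: Copper-catalysed Grignard opening of the oxirane at its CH2 terminus followed by base-induced closure of chlorohydrin 3 (epichlorohydrin as a linchpin) moves the epoxide to the other side without touching the stereocentre, so the bought S centre becomes C15.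

Step 2
Reactants: 4 (S)-1,2-epoxytridecane; 5 3-chloropropan-1-ol
Product: 7 (S)-hexadecane-1,5-diol, via Normant reagent 6 (not isolated)
Conditions: 5, i-PrMgCl (1.0 equiv), THF, −20 °C; Mg, reflux; then 4, CuI (10 mol %), −30 → 0 °C; 1 M HCl
Reagents that add atoms: 3-chloropropan-1-ol (5), OCCCCl
Why: Copper-catalysed opening of the terminal epoxide at C14 by the Normant reagent, a Grignard reagent that carries its own magnesium alkoxide, delivers C11–C13 with O11 already free and leaves C15 untouched.

Step 3
Reactants: 7 (S)-hexadecane-1,5-diol; 8 allyl acetate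
Product: 10 (4R,8S)-nonadec-1-ene-4,8-diol, via hydroxy aldehyde 9 (not isolated)
Conditions: [Ir(cod)Cl]2 (2.5 mol %), (S)-BINAP (5 mol %), 4-chloro-3-nitrobenzoic acid (10 mol %), Cs2CO3 (20 mol %), 8 (2 equiv), THF, 100 °C, sealed tube
Reagents that add atoms: allyl acetate (8), C=CCOC(C)=O
Why: Iridium-catalysed transfer-hydrogenative carbonyl allylation (Krische allylation), in which the primary alcohol is dehydrogenated in preference to the secondary C15 carbinol and the chiral π-allyliridium C,O-benzoate complex adds to the transient aldehyde 9 through a closed chair, so that C11 is set as R under catalyst control without influence of the remote C15.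

Step 4
Reactants: 10 (4R,8S)-nonadec-1-ene-4,8-diol; 11 chlorotris(trimethylsilyl)silane
Product: 12 (4R,8S)-4,8-bis{[tris(trimethylsilyl)silyl]oxy}nonadec-1-ene
Conditions: 11 (2.4 equiv), DMAP (3 equiv), CH2Cl2, rt
Reagents that add atoms: chlorotris(trimethylsilyl)silane (11), C[Si](C)(C)[Si](Cl)([Si](C)(C)C)[Si](C)(C)C
Why: DMAP-promoted O-silylation of both secondary alcohols installs at O11 the very large β-silyloxy group that will steer the cascade and masks O15 with the same group, so no differentiation of the two hydroxyls is needed.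

Step 5
Reactants: 12 (4R,8S)-4,8-bis{[tris(trimethylsilyl)silyl]oxy}nonadec-1-ene
Product: 14 (3R,7S)-3,7-bis{[tris(trimethylsilyl)silyl]oxy}octadecanal, via glycol 13 (not isolated)
Conditions: OsO4 (2 mol %), NaIO4 (4 equiv), 2,6-lutidine (2 equiv), dioxane/H2O (3:1), rt
Reagents that add atoms: osmium tetroxide, O=[Os](=O)(=O)=O; sodium periodate (terminal oxidant that restores it), [Na+].[O-]I(=O)(=O)=O
Why: Lemieux–Johnson cleavage (catalytic dihydroxylation to glycol 13, then periodate scission) of the only C=C bond gives the C9 aldehyde; the buffered periodate system is chosen over ozone to keep a strong electrophilic oxidant away from the Si–Si bonds, and lutidine limits over-oxidation and β-elimination.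

Step 6
Reactants: 15 tetrahydrofuran; 11 chlorotris(trimethylsilyl)silane
Product: 17 (ethenyloxy)tris(trimethylsilyl)silane, via lithium ethenolate 16 (not isolated)
Conditions: n-BuLi (1.0 equiv), THF, rt → 35 °C; then 11, DMPU, 0 °C → rt
Reagents that add atoms: chlorotris(trimethylsilyl)silane (11), C[Si](C)(C)[Si](Cl)([Si](C)(C)C)[Si](C)(C)C
Why: The known cycloreversion of 2-lithiotetrahydrofuran gives ethene and the lithium enolate of acetaldehyde, which is O-silylated by the chlorosilane to the enol ether.

Step 7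
Reactants: 14 (3R,7S)-3,7-bis{[tris(trimethylsilyl)silyl]oxy}octadecanal; 17 (ethenyloxy)tris(trimethylsilyl)silane
Product: 20 (3R,5R,7R,9R,13S)-3,5,7,9,13-pentakis{[tris(trimethylsilyl)silyl]oxy}tetracosanal, via mono-adduct aldehyde 18 (not isolated), via bis-adduct aldehyde 19 (not isolated)
Conditions: 17 (3.3 equiv, in three portions), HNTf2 (0.1 mol %), CH2Cl2, −40 °C → rt
Reagents that add atoms: (ethenyloxy)tris(trimethylsilyl)silane (17), C=CO[Si]([Si](C)(C)C)([Si](C)(C)C)[Si](C)(C)C
Why: Triflimide-catalysed Mukaiyama aldol cascade (closest known reaction type: the double and triple aldol cascades of this acetaldehyde-derived enol ether with simple aldehydes), in which HNTf2 releases the silyl triflimide, this activates the aldehyde as a silyloxocarbenium ion, the enol ether adds through an open transition state, and its silyl group ends on the new oxygen while the next aldehyde (C7, then C5, then C3) is set free. No ring is closed; the bonds C8–C9, C6–C7 and C4–C5 form in sequence. C9 is controlled by C11, C7 by C9 and C5 by C7, each through the β-silyloxy group: the very large silyl ether fixes the conformation of the β-silyloxy oxocarbenium ion so that the enol ether adds 1,3-syn, the sense characteristic of β-tris(trimethylsilyl)silyloxy aldehydes and opposite to the 1,3-anti preference of small β-alkoxy groups. The step needs three additions and no fourth, and no self-condensation of the product aldehydes; each addition should be slower than the one before as the chain gathers bulk, the enol ether is dosed in three portions of 1.1 equivalents, and the bulky silyl groups keep the aldehydes from enolising or oligomerising at this acid loading. The C15 silyl ether is a spectator and the remote centre has no influence.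

Step 8
Reactants: 20 (3R,5R,7R,9R,13S)-3,5,7,9,13-pentakis{[tris(trimethylsilyl)silyl]oxy}tetracosanal; 21 methyl 2-[bis(2,2,2-trifluoroethoxy)phosphoryl]acetate
Product: 22 methyl (2Z,5S,7S,9R,11R,15S)-5,7,9,11,15-pentakis{[tris(trimethylsilyl)silyl]oxy}hexacos-2-enoate
Conditions: 21 (1.3 equiv), KN(SiMe3)2 (1.25 equiv), 18-crown-6 (3 equiv), THF, −78 °C
Reagents that add atoms: methyl 2-[bis(2,2,2-trifluoroethoxy)phosphoryl]acetate (21), COC(=O)CP(=O)(OCC(F)(F)F)OCC(F)(F)F
Why: Still–Gennari olefination, in which the electron-poor phosphonate anion adds to the unhindered CH2–CHO terminus and the oxaphosphetane collapses fast, should give the Z-enoate needed for ring closure, while the non-nucleophilic conditions at −78 °C leave the β-silyloxy group in place.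

Step 9
Reactants: 22 methyl (2Z,5S,7S,9R,11R,15S)-5,7,9,11,15-pentakis{[tris(trimethylsilyl)silyl]oxy}hexacos-2-enoate
Product: 24 (6S)-6-[(2R,4R,6R,10S)-2,4,6,10-tetrahydroxyhenicosyl]-5,6-dihydro-2H-pyran-2-one, via pentahydroxy ester 23 (not isolated)
Conditions: HF·pyridine, THF, 0 °C → rt; then PPTS (cat.), benzene, rt
Reagents that add atoms: none
Why: Acidic fluoride desilylation frees the five hydroxyls, and O5, held next to the ester by the Z double bond, closes the six-membered lactone by acyl substitution with loss of methanol; the acidic medium disfavours conjugate addition of O7 to C3 and no stereocentre is touched.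

**Compound list**

1 | (S)-epichlorohydrin | ClC[C@@H]1CO1 | starting material
2 | decylmagnesium bromide | CCCCCCCCCC[Mg]Br | starting material
3 | (S)-1-chlorotridecan-2-ol | ClC[C@@H](O)CCCCCCCCCCC | intermediate
4 | (S)-1,2-epoxytridecane | CCCCCCCCCCC[C@H]1CO1 | intermediate
5 | 3-chloropropan-1-ol | OCCCCl | starting material
6 | chloromagnesium 3-(chloromagnesio)propan-1-olate (Normant reagent) | Cl[Mg]CCCO[Mg]Cl | intermediate
7 | (S)-hexadecane-1,5-diol | CCCCCCCCCCC[C@H](O)CCCCO | intermediate
8 | allyl acetate | C=CCOC(C)=O | starting material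
9 | (S)-5-hydroxyhexadecanal | CCCCCCCCCCC[C@H](O)CCCC=O | intermediate
10 | (4R,8S)-nonadec-1-ene-4,8-diol | CCCCCCCCCCC[C@H](O)CCC[C@@H](O)CC=C | intermediate
11 | chlorotris(trimethylsilyl)silane | C[Si](C)(C)[Si](Cl)([Si](C)(C)C)[Si](C)(C)C | starting material
12 | (4R,8S)-4,8-bis{[tris(trimethylsilyl)silyl]oxy}nonadec-1-ene | CCCCCCCCCCC[C@H](O[Si]([Si](C)(C)C)([Si](C)(C)C)[Si](C)(C)C)CCC[C@@H](O[Si]([Si](C)(C)C)([Si](C)(C)C)[Si](C)(C)C)CC=C | intermediate
13 | (4R,8S)-4,8-bis{[tris(trimethylsilyl)silyl]oxy}nonadecane-1,2-diol (mixture at C2) | CCCCCCCCCCC[C@H](O[Si]([Si](C)(C)C)([Si](C)(C)C)[Si](C)(C)C)CCC[C@@H](O[Si]([Si](C)(C)C)([Si](C)(C)C)[Si](C)(C)C)CC(O)CO | intermediate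
14 | (3R,7S)-3,7-bis{[tris(trimethylsilyl)silyl]oxy}octadecanal | CCCCCCCCCCC[C@H](O[Si]([Si](C)(C)C)([Si](C)(C)C)[Si](C)(C)C)CCC[C@@H](O[Si]([Si](C)(C)C)([Si](C)(C)C)[Si](C)(C)C)CC=O | intermediate
15 | tetrahydrofuran | C1CCOC1 | starting material
16 | lithium ethenolate | [Li]OC=C | intermediate
17 | (ethenyloxy)tris(trimethylsilyl)silane | C=CO[Si]([Si](C)(C)C)([Si](C)(C)C)[Si](C)(C)C | intermediate
18 | (3R,5R,9S)-3,5,9-tris{[tris(trimethylsilyl)silyl]oxy}icosanal | CCCCCCCCCCC[C@H](O[Si]([Si](C)(C)C)([Si](C)(C)C)[Si](C)(C)C)CCC[C@@H](O[Si]([Si](C)(C)C)([Si](C)(C)C)[Si](C)(C)C)C[C@@H](O[Si]([Si](C)(C)C)([Si](C)(C)C)[Si](C)(C)C)CC=O | intermediate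
19 | (3R,5R,7R,11S)-3,5,7,11-tetrakis{[tris(trimethylsilyl)silyl]oxy}docosanal | CCCCCCCCCCC[C@H](O[Si]([Si](C)(C)C)([Si](C)(C)C)[Si](C)(C)C)CCC[C@@H](O[Si]([Si](C)(C)C)([Si](C)(C)C)[Si](C)(C)C)C[C@@H](O[Si]([Si](C)(C)C)([Si](C)(C)C)[Si](C)(C)C)C[C@@H](O[Si]([Si](C)(C)C)([Si](C)(C)C)[Si](C)(C)C)CC=O | intermediate
20 | (3R,5R,7R,9R,13S)-3,5,7,9,13-pentakis{[tris(trimethylsilyl)silyl]oxy}tetracosanal | CCCCCCCCCCC[C@H](O[Si]([Si](C)(C)C)([Si](C)(C)C)[Si](C)(C)C)CCC[C@@H](O[Si]([Si](C)(C)C)([Si](C)(C)C)[Si](C)(C)C)C[C@@H](O[Si]([Si](C)(C)C)([Si](C)(C)C)[Si](C)(C)C)C[C@@H](O[Si]([Si](C)(C)C)([Si](C)(C)C)[Si](C)(C)C)C[C@@H](O[Si]([Si](C)(C)C)([Si](C)(C)C)[Si](C)(C)C)CC=O | intermediate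
21 | methyl 2-[bis(2,2,2-trifluoroethoxy)phosphoryl]acetate | COC(=O)CP(=O)(OCC(F)(F)F)OCC(F)(F)F | starting material
22 | methyl (2Z,5S,7S,9R,11R,15S)-5,7,9,11,15-pentakis{[tris(trimethylsilyl)silyl]oxy}hexacos-2-enoate | CCCCCCCCCCC[C@H](O[Si]([Si](C)(C)C)([Si](C)(C)C)[Si](C)(C)C)CCC[C@@H](O[Si]([Si](C)(C)C)([Si](C)(C)C)[Si](C)(C)C)C[C@@H](O[Si]([Si](C)(C)C)([Si](C)(C)C)[Si](C)(C)C)C[C@@H](O[Si]([Si](C)(C)C)([Si](C)(C)C)[Si](C)(C)C)C[C@@H](O[Si]([Si](C)(C)C)([Si](C)(C)C)[Si](C)(C)C)C/C=C\C(=O)OC | intermediate
23 | methyl (2Z,5S,7S,9R,11R,15S)-5,7,9,11,15-pentahydroxyhexacos-2-enoate | CCCCCCCCCCC[C@H](O)CCC[C@@H](O)C[C@@H](O)C[C@@H](O)C[C@@H](O)C/C=C\C(=O)OC | intermediate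
24 | (6S)-6-[(2R,4R,6R,10S)-2,4,6,10-tetrahydroxyhenicosyl]-5,6-dihydro-2H-pyran-2-one | CCCCCCCCCCC[C@H](O)CCC[C@@H](O)C[C@@H](O)C[C@@H](O)C[C@@H]1CC=CC(=O)O1 | target

**Count and risks**

Total step count: 9. Longest linear sequence: 8 steps (steps 1–5 and 7–9); step 6 makes the enol ether.

Steps most likely to fail:

1. Step 7. The third addition is the slowest, so conversion may stall or stereocontrol at C5 may erode, and double, triple and fourfold adducts may form side by side. The fallback sets out from 14: the enol ether 17 is limited to 2.1 equiv and the bis-adduct aldehyde 19 is isolated, so only two centres are relayed. C5 is then set under catalyst control and the ring is formed at once by a hetero-Diels–Alder reaction of 19 with (E)-1-methoxybuta-1,3-diene. The catalyst would be the chloride complex of trivalent chromium with the tridentate Schiff base from cis-1-amino-2-indanol and 3-(1-adamantyl)-2-hydroxy-5-methylbenzaldehyde, [Cr(L)Cl], in the enantiomer that gives the 6S adduct, with 4 Å sieves. This should give the cis methyl acetal F1. Hydrolysis (PPTS, aqueous acetone) should give the lactol F2, oxidation with MnO2 in CH2Cl2 the silylated lactone F3, and HF·pyridine removes the four silyl groups, so the fallback comes back to the route at 24.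

2. Step 9. Fluoride may cleave the five very hindered Si–O bonds slowly or incompletely, and long exposure invites conjugate addition of the freed C7 hydroxyl to C3. The fallback sets out from 22 and uses the photolability of the polysilane group instead of attack at silicon. Irradiation at 254 nm in MeOH/CH2Cl2, kept short and monitored to limit Z/E isomerisation, should give the pentahydroxy ester 23 as an isolated compound. It is then closed in a separate operation with PPTS in benzene, coming back to the route at 24. This fallback makes no compound outside the list; its entry is F0.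

3. Step 5. Si–Si bonds may be oxidised in competition with the alkene, or the β-silyloxy group may be eliminated from the aldehyde. The fallback sets out from 10 and cleaves the alkene before any Si–Si bond is present. Ozonolysis in CH2Cl2/MeOH at −78 °C with Me2S work-up, then p-TsOH (cat.) in MeOH, should give the dimethyl acetal diol F4. Silylation with 11 and DMAP as in step 4 should give the bis(sisyl ether) acetal F5. Mild hydrolysis (p-TsOH cat., wet acetone), which sisyl ethers should survive, unmasks the aldehyde and comes back to the route at 14.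

**Further compounds**

F1 | step 7 | (2R,6S)-2-methoxy-6-[(2S,4R,6R,10S)-2,4,6,10-tetrakis{[tris(trimethylsilyl)silyl]oxy}henicosyl]-5,6-dihydro-2H-pyran | CCCCCCCCCCC[C@H](O[Si]([Si](C)(C)C)([Si](C)(C)C)[Si](C)(C)C)CCC[C@@H](O[Si]([Si](C)(C)C)([Si](C)(C)C)[Si](C)(C)C)C[C@@H](O[Si]([Si](C)(C)C)([Si](C)(C)C)[Si](C)(C)C)C[C@@H](O[Si]([Si](C)(C)C)([Si](C)(C)C)[Si](C)(C)C)C[C@@H]1CC=C[C@H](OC)O1
F2 | step 7 | (6S)-6-[(2S,4R,6R,10S)-2,4,6,10-tetrakis{[tris(trimethylsilyl)silyl]oxy}henicosyl]-5,6-dihydro-2H-pyran-2-ol (mixture at C2) | CCCCCCCCCCC[C@H](O[Si]([Si](C)(C)C)([Si](C)(C)C)[Si](C)(C)C)CCC[C@@H](O[Si]([Si](C)(C)C)([Si](C)(C)C)[Si](C)(C)C)C[C@@H](O[Si]([Si](C)(C)C)([Si](C)(C)C)[Si](C)(C)C)C[C@@H](O[Si]([Si](C)(C)C)([Si](C)(C)C)[Si](C)(C)C)C[C@@H]1CC=CC(O)O1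
F3 | step 7 | (6S)-6-[(2S,4R,6R,10S)-2,4,6,10-tetrakis{[tris(trimethylsilyl)silyl]oxy}henicosyl]-5,6-dihydro-2H-pyran-2-one | CCCCCCCCCCC[C@H](O[Si]([Si](C)(C)C)([Si](C)(C)C)[Si](C)(C)C)CCC[C@@H](O[Si]([Si](C)(C)C)([Si](C)(C)C)[Si](C)(C)C)C[C@@H](O[Si]([Si](C)(C)C)([Si](C)(C)C)[Si](C)(C)C)C[C@@H](O[Si]([Si](C)(C)C)([Si](C)(C)C)[Si](C)(C)C)C[C@@H]1CC=CC(=O)O1
F0 | step 9 | none | none
F4 | step 5 | (3R,7S)-1,1-dimethoxyoctadecane-3,7-diol | CCCCCCCCCCC[C@H](O)CCC[C@@H](O)CC(OC)OC
F5 | step 5 | (3R,7S)-1,1-dimethoxy-3,7-bis{[tris(trimethylsilyl)silyl]oxy}octadecane | CCCCCCCCCCC[C@H](O[Si]([Si](C)(C)C)([Si](C)(C)C)[Si](C)(C)C)CCC[C@@H](O[Si]([Si](C)(C)C)([Si](C)(C)C)[Si](C)(C)C)CC(OC)OC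
A1 | direct plan | dodecanal | CCCCCCCCCCCC=O
A2 | direct plan | (S)-pentadec-1-en-4-ol | CCCCCCCCCCC[C@H](O)CC=C
A3 | direct plan | (4R,8S)-8-(tert-butyldimethylsilyloxy)nonadec-1-en-4-ol | CCCCCCCCCCC[C@H](O[Si](C)(C)C(C)(C)C)CCC[C@@H](O)CC=C
A4 | direct plan | (4S,6R,8R,12S)-12-(tert-butyldimethylsilyloxy)tricos-1-ene-4,6,8-triol | CCCCCCCCCCC[C@H](O[Si](C)(C)C(C)(C)C)CCC[C@@H](O)C[C@@H](O)C[C@@H](O)CC=C
A5 | direct plan | (6S)-6-[(2S,4R,6R,10S)-2,4,6,10-tetrakis(tert-butyldimethylsilyloxy)henicosyl]-5,6-dihydro-2H-pyran-2-one | CCCCCCCCCCC[C@H](O[Si](C)(C)C(C)(C)C)CCC[C@@H](O[Si](C)(C)C(C)(C)C)C[C@@H](O[Si](C)(C)C(C)(C)C)C[C@@H](O[Si](C)(C)C(C)(C)C)C[C@@H]1CC=CC(=O)O1
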